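**Strategy**

The target is cut at the methylene bridge into butyrylfilicinic acid (ring A) and 8-butyryl-5,7-dihydroxy-2,2-dimethylchromene, whose benzene ring B is assembled from two small unsaturated pieces. A Danheiser benzannulation of a 3-alkoxycyclobutenone with a siloxyalkyne bearing the ketal-masked butyryl group makes the C8–C8a and C6–C7 bonds and closes ring B in one operation. It exploits the 1,3,5-trioxygenation of ring B: the oxygen on C8a, beside the acyl carbon C8, is born as the only free phenol, while the C7 and C5 oxygens arrive as TIPS and MOM ethers, so the pyran ring (O1–C2) can be annulated in one orientation only.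

Key step: step 8

Remark: the enolised triones (5, 28, 30, ring A of 32) are written as single tautomers that interconvert freely; the target has no stereocentre, and the one stereocentre of transient 16 (racemic) disappears within the same step.

**Route**

Step 1
Reactants: 1 ethoxyacetylene; 2 acetone
Product: 4 3-ethoxycyclobut-2-en-1-one, via ketene 3 (not isolated)
Conditions: acetone pyrolysed (ca. 700 °C, ketene generator), ketene stream passed into 1, CH2Cl2, −20 → 0 °C
Reagents that add atoms: none
Why: The thermal [2+2] cycloaddition of ketene with an alkoxyalkyne is an established entry to 3-alkoxycyclobutenones, the nucleophilic terminal alkyne carbon bonding to the ketene carbonyl carbon.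

Step 2
Reactants: 4 3-ethoxycyclobut-2-en-1-one
Product: 5 cyclobutane-1,3-dione
Conditions: cold 90% H2SO4, −10 → 0 °C; then ice, Et2O extraction; used at once
Reagents that add atoms: water, O
Why: Acid hydrolysis of the vinylogous ester (addition–elimination at C3) should give the dione, which is kept cold and carried on directly because it degrades on storage.

Step 3
Reactants: 5 cyclobutane-1,3-dione
Product: 6 3-(methoxymethoxy)cyclobut-2-en-1-one
Conditions: MOMCl, i-Pr2NEt, CH2Cl2, −20 → 0 °C
Reagents that add atoms: chloromethyl methyl ether (MOMCl), COCCl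
Why: O-alkylation of the strongly acidic enol of a cyclic 1,3-dione with the hard electrophile MOMCl should give the enol MOM ether, as it does for other cyclic 1,3-diones.

Step 4
Reactants: 7 butyryl chloride; 8 bis(trimethylsilyl)acetylene
Product: 9 1-(trimethylsilyl)hex-1-yn-3-one
Conditions: AlCl3, CH2Cl2, 0 °C
Reagents that add atoms: none
Why: Friedel–Crafts-type acylation of the bis-silylalkyne proceeds by ipso substitution of one silyl group and stops at the mono-ynone because the product is deactivated.

Step 5
Reactants: 9 1-(trimethylsilyl)hex-1-yn-3-one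
Product: 10 2-propyl-2-[(trimethylsilyl)ethynyl]-1,3-dioxolane
Conditions: Me3SiOCH2CH2OSiMe3, Me3SiOTf (cat.), CH2Cl2, −78 → −20 °C
Reagents that add atoms: 1,2-bis(trimethylsilyloxy)ethane, C[Si](C)(C)OCCO[Si](C)(C)C
Why: Ketalisation with the bis-silyl ether of ethylene glycol under silyl triflate catalysis (Noyori conditions) runs at low temperature and so avoids conjugate addition of the diol to the ynone.

Step 6
Reactants: 10 2-propyl-2-[(trimethylsilyl)ethynyl]-1,3-dioxolane
Product: 11 2-ethynyl-2-propyl-1,3-dioxolane
Conditions: K2CO3 (cat.), MeOH, rt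
Reagents that add atoms: none
Why: Carbonate-catalysed methanolysis of the alkynyl C–Si bond (protodesilylation) is mild and leaves the base-stable ketal untouched.

Step 7
Reactants: 11 2-ethynyl-2-propyl-1,3-dioxolane
Product: 14 2-propyl-2-[(triisopropylsilyloxy)ethynyl]-1,3-dioxolane, via lithium acetylide 12 (not isolated), via lithium ynolate 13 (not isolated)
Conditions: n-BuLi, THF, −78 °C; LiOOt-Bu (from t-BuOOH and LiN(SiMe3)2), −78 → 0 °C; i-Pr3SiOTf, −78 → 0 °C
Reagents that add atoms: tert-butyl hydroperoxide, CC(C)(C)OO; triisopropylsilyl trifluoromethanesulfonate, CC(C)[Si](OS(=O)(=O)C(F)(F)F)(C(C)C)C(C)C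
Why: The lithium acetylide attacks the electrophilic oxygen of lithium tert-butyl peroxide to give the ynolate (acetylide oxygenation), and the bulky silyl triflate then silylates it on oxygen to give the siloxyalkyne instead of a silylketene.

Step 8
Reactants: 6 3-(methoxymethoxy)cyclobut-2-en-1-one; 14 2-propyl-2-[(triisopropylsilyloxy)ethynyl]-1,3-dioxolane
Product: 19 2-(2-propyl-1,3-dioxolan-2-yl)-5-(methoxymethoxy)-3-(triisopropylsilyloxy)phenol, via vinylketene 15 (not isolated), via vinylcyclobutenone 16 (not isolated), via dienylketene 17 (not isolated), via cyclohexadienone 18 (not isolated)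
Conditions: toluene, 80 °C then 110 °C (sealed tube)
Reagents that add atoms: none
Why: Heating opens cyclobutenone 6 by a 4π electrocyclic reaction to vinylketene 15, which adds the siloxyalkyne across its ketene C=C in a [2+2] cycloaddition; the resulting 4-vinylcyclobutenone 16 opens again to dienylketene 17, and 6π electrocyclisation followed by tautomerisation of dienone 18 gives phenol 19. This is the Danheiser benzannulation in its known siloxyalkyne variant, which delivers resorcinol monosilyl ethers. Ring B is closed by a thermal disrotatory 6π electrocyclisation that re-forms the C8a–C4a bond after the cycloaddition has made the two new bonds C8–C8a and C6–C7. No stereocentre results, because the single one in 16 is erased by ring opening and aromatisation. The selectivity needed is the regiochemistry of the ketene–alkyne addition: the alkyne carbon remote from oxygen is the nucleophilic terminus of the ynol ether and bonds to the electrophilic ketene carbonyl carbon, so the ketal-bearing carbon ends up beside the free phenol and the three oxygens appear as OH, OTIPS and OMOM. The bulky TIPS group suppresses silyl transfer to the new phenol, and the ketal keeps the acyl carbon from deactivating the alkyne.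

Step 9
Reactants: 19 2-(2-propyl-1,3-dioxolan-2-yl)-5-(methoxymethoxy)-3-(triisopropylsilyloxy)phenol; 20 3-methylbut-2-enal
Product: 22 2-[5-(methoxymethoxy)-2,2-dimethyl-7-(triisopropylsilyloxy)-2H-chromen-8-yl]-2-propyl-1,3-dioxolane, via ortho-quinone methide 21 (not isolated)
Conditions: 3-methylbut-2-enal (3 equiv), pyridine, 140 °C (sealed tube)
Reagents that add atoms: none
Why: Base-mediated condensation of the electron-rich phenol with the enal at C4a, its only free ortho carbon (Knoevenagel-type C-alkylation and dehydration), should give an ortho-quinone methide that closes by oxa-6π electrocyclisation to the 2,2-dimethyl-2H-chromene, and pyridine keeps the ketal, MOM and TIPS groups intact.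

Step 10
Reactants: 22 2-[5-(methoxymethoxy)-2,2-dimethyl-7-(triisopropylsilyloxy)-2H-chromen-8-yl]-2-propyl-1,3-dioxolane
Product: 25 1-(5,7-dihydroxy-2,2-dimethyl-2H-chromen-8-yl)butan-1-one, via desilylated ketal 23 (not isolated), via MOM-protected ketone 24 (not isolated)
Conditions: Bu4NF, THF, 0 °C; then 2 M HCl, MeOH–H2O, 40 °C
Reagents that add atoms: water, O
Why: Fluoride cleaves the aryl silyl ether, after which dilute methanolic HCl hydrolyses the very labile aryl ketal and then the MOM ether (acetal cleavage), conditions that acyl-substituted 2,2-dimethylchromenes normally tolerate.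

Step 11
Reactants: 26 phloroglucinol; 7 butyryl chloride
Product: 27 1-(2,4,6-trihydroxyphenyl)butan-1-one
Conditions: AlCl3 (3 equiv), PhNO2–CH2Cl2, rt → 50 °C; aq HCl work-up
Reagents that add atoms: none
Why: Friedel–Crafts C-acylation of phloroglucinol stops at the monoketone because the acyl group deactivates the ring toward a second acylation.

Step 12
Reactants: 27 1-(2,4,6-trihydroxyphenyl)butan-1-one
Product: 28 butyrylfilicinic acid (2-butanoyl-3,5-dihydroxy-6,6-dimethylcyclohexa-2,4-dien-1-one)
Conditions: NaOMe (4 equiv), MeI (2.5 equiv), MeOH, 0 °C → rt; aq HCl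
Reagents that add atoms: iodomethane, CI
Why: Twofold base-mediated C-methylation of the acylphloroglucinol at one ring carbon (dearomatising geminal dimethylation) is the classical entry to acylfilicinic acids, with under- and over-methylated by-products removed by crystallisation.

Step 13
Reactants: 28 butyrylfilicinic acid; 29 Eschenmoser's salt (N,N-dimethylmethyleneiminium iodide)
Product: 30 2-butanoyl-4-[(dimethylamino)methyl]-3,5-dihydroxy-6,6-dimethylcyclohexa-2,4-dien-1-one hydroiodide
Conditions: MeCN, 0 °C → rt; salt isolated by trituration with Et2O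
Reagents that add atoms: none
Why: Mannich aminomethylation of the only nucleophilic ring carbon of the enolised trione with the preformed iminium salt should be fast at room temperature and gives a storable precursor of the methylene trione.

Step 14
Reactants: 30 Mannich base hydroiodide of butyrylfilicinic acid; 25 1-(5,7-dihydroxy-2,2-dimethyl-2H-chromen-8-yl)butan-1-one
Product: 32 target, via methylene trione 31 (not isolated)
Conditions: NaOAc (2 equiv), MeCN, 60 °C
Reagents that add atoms: none
Why: Buffering with NaOAc lets the Mannich base lose dimethylamine (E1cB elimination) to the 2-methylene-1,3-dione, which is captured by C6 of the chromene, its only free aromatic carbon and one activated by two flanking hydroxyls (Michael addition, alkylation by a Mannich base).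

**Compound list**

1 | ethoxyacetylene | CCOC#C | starting material
2 | acetone | CC(C)=O | starting material
3 | ketene | C=C=O | intermediate (not isolated)
4 | 3-ethoxycyclobut-2-en-1-one | CCOC1=CC(=O)C1 | intermediate
5 | cyclobutane-1,3-dione | O=C1CC(=O)C1 | intermediate
6 | 3-(methoxymethoxy)cyclobut-2-en-1-one | O=C1C=C(OCOC)C1 | intermediate
7 | butyryl chloride | CCCC(Cl)=O | starting material
8 | bis(trimethylsilyl)acetylene | C[Si](C)(C)C#C[Si](C)(C)C | starting material
9 | 1-(trimethylsilyl)hex-1-yn-3-one | CCCC(=O)C#C[Si](C)(C)C | intermediate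
10 | 2-propyl-2-[(trimethylsilyl)ethynyl]-1,3-dioxolane | CCCC1(C#C[Si](C)(C)C)OCCO1 | intermediate
11 | 2-ethynyl-2-propyl-1,3-dioxolane | CCCC1(C#C)OCCO1 | intermediate
12 | lithium acetylide of 11 | [Li]C#CC1(CCC)OCCO1 | intermediate (not isolated)
13 | lithium 2-(2-propyl-1,3-dioxolan-2-yl)ethynolate | [Li+].[O-]C#CC1(CCC)OCCO1 | intermediate (not isolated)
14 | 2-propyl-2-[(triisopropylsilyloxy)ethynyl]-1,3-dioxolane | CCCC1(C#CO[Si](C(C)C)(C(C)C)C(C)C)OCCO1 | intermediate
15 | 3-(methoxymethoxy)buta-1,3-dien-1-one (vinylketene) | C=C(OCOC)C=C=O | intermediate (not isolated)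
16 | 4-[1-(methoxymethoxy)ethenyl]-2-(2-propyl-1,3-dioxolan-2-yl)-3-(triisopropylsilyloxy)cyclobut-2-en-1-one (racemic) | CCCC1(OCCO1)C1=C(O[Si](C(C)C)(C(C)C)C(C)C)C(C(=C)OCOC)C1=O | intermediate (not isolated)
17 | (3E)-5-(methoxymethoxy)-2-(2-propyl-1,3-dioxolan-2-yl)-3-(triisopropylsilyloxy)hexa-1,3,5-trien-1-one (dienylketene, carbon chain cis across C3=C4) | O=C=C(C1(CCC)OCCO1)/C(O[Si](C(C)C)(C(C)C)C(C)C)=C\C(OCOC)=C | intermediate (not isolated)
18 | 5-(methoxymethoxy)-2-(2-propyl-1,3-dioxolan-2-yl)-3-(triisopropylsilyloxy)cyclohexa-2,4-dien-1-one | O=C1CC(OCOC)=CC(O[Si](C(C)C)(C(C)C)C(C)C)=C1C1(CCC)OCCO1 | intermediate (not isolated)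
19 | 2-(2-propyl-1,3-dioxolan-2-yl)-5-(methoxymethoxy)-3-(triisopropylsilyloxy)phenol | CCCC1(c2c(O)cc(OCOC)cc2O[Si](C(C)C)(C(C)C)C(C)C)OCCO1 | intermediate
20 | 3-methylbut-2-enal | CC(C)=CC=O | starting material
21 | (6Z)-5-(methoxymethoxy)-6-(3-methylbut-2-en-1-ylidene)-2-(2-propyl-1,3-dioxolan-2-yl)-3-(triisopropylsilyloxy)cyclohexa-2,4-dien-1-one (ortho-quinone methide) | CC(C)=C/C=C1/C(OCOC)=CC(O[Si](C(C)C)(C(C)C)C(C)C)=C(C2(CCC)OCCO2)C1=O | intermediate (not isolated)
22 | 2-[5-(methoxymethoxy)-2,2-dimethyl-7-(triisopropylsilyloxy)-2H-chromen-8-yl]-2-propyl-1,3-dioxolane | CCCC1(OCCO1)c1c(O[Si](C(C)C)(C(C)C)C(C)C)cc(OCOC)c2C=CC(C)(C)Oc12 | intermediate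
23 | 5-(methoxymethoxy)-2,2-dimethyl-8-(2-propyl-1,3-dioxolan-2-yl)-2H-chromen-7-ol | CCCC1(OCCO1)c1c(O)cc(OCOC)c2C=CC(C)(C)Oc12 | intermediate (not isolated)
24 | 1-[7-hydroxy-5-(methoxymethoxy)-2,2-dimethyl-2H-chromen-8-yl]butan-1-one | CCCC(=O)c1c(O)cc(OCOC)c2C=CC(C)(C)Oc12 | intermediate (not isolated)
25 | 1-(5,7-dihydroxy-2,2-dimethyl-2H-chromen-8-yl)butan-1-one | CCCC(=O)c1c(O)cc(O)c2C=CC(C)(C)Oc12 | intermediate
26 | phloroglucinol (benzene-1,3,5-triol) | Oc1cc(O)cc(O)c1 | starting material
27 | 1-(2,4,6-trihydroxyphenyl)butan-1-one | CCCC(=O)c1c(O)cc(O)cc1O | intermediate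
28 | butyrylfilicinic acid (2-butanoyl-3,5-dihydroxy-6,6-dimethylcyclohexa-2,4-dien-1-one) | CCCC(=O)C1=C(O)C=C(O)C(C)(C)C1=O | intermediate
29 | Eschenmoser's salt (N,N-dimethylmethyleneiminium iodide) | C=[N+](C)C.[I-] | starting material
30 | 2-butanoyl-4-[(dimethylamino)methyl]-3,5-dihydroxy-6,6-dimethylcyclohexa-2,4-dien-1-one hydroiodide | CCCC(=O)C1=C(O)C(C[NH+](C)C)=C(O)C(C)(C)C1=O.[I-] | intermediate
31 | 2-butanoyl-3-hydroxy-6,6-dimethyl-4-methylidenecyclohex-2-ene-1,5-dione | CCCC(=O)C1=C(O)C(=C)C(=O)C(C)(C)C1=O | intermediate (not isolated)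
32 | target | CCCC(=O)C1=C(O)C(Cc2c(O)c3c(c(C(=O)CCC)c2O)OC(C)(C)C=C3)=C(O)C(C)(C)C1=O | target

**Step count**

Total: 14 steps. Longest linear sequence: 8 steps (steps 4, 5, 6, 7, 8, 9, 10 and 14).

**Steps most likely to fail**

Step 8. The alkoxy group stabilises the cyclobutenone as a vinylogous ester, so opening to the vinylketene may be too slow. The ketene may also be lost to self-condensation before the hindered, ketal-bearing alkyne carbon adds, in which case ring B would not form. The fallback sets out from 27 and comes back to the route at 25; it takes the regiocontrol from hydrogen bonding instead of from ring synthesis. Compound 27 is treated with MOMCl (2.2 equiv) and i-Pr2NEt in CH2Cl2 at 0 °C, which leaves the carbonyl-chelated hydroxyl free and should give 1-[2-hydroxy-4,6-bis(methoxymethoxy)phenyl]butan-1-one F1. That last phenol is alkylated with 3-chloro-3-methylbut-1-yne (K2CO3, KI, CuI cat., DMF, 60 °C) to the aryl propargyl ether 1-{2,4-bis(methoxymethoxy)-6-[(2-methylbut-3-yn-2-yl)oxy]phenyl}butan-1-one F2. Heating in N,N-diethylaniline at 160 °C (propargyl Claisen rearrangement, 1,5-hydrogen shift and oxa-6π closure at the only free ortho carbon) should give 1-[5,7-bis(methoxymethoxy)-2,2-dimethyl-2H-chromen-8-yl]butan-1-one F3. HCl in MeOH at 40 °C then removes both MOM groups to reach 25.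

Step 9. C-alkylation of a monophenol at C4a may be slow, the enal may attack C6 (para to the phenol) without leading on to product, or the ortho ketal may be opened by the neighbouring phenol at 140 °C. The fallback sets out from 19 and comes back at 22; it forms the O–C2 bond first. Compound 19 is O-alkylated with 3-chloro-3-methylbut-1-yne (DBU, CuCl2 cat., MeCN, 0 °C) to 2-[4-(methoxymethoxy)-2-[(2-methylbut-3-yn-2-yl)oxy]-6-(triisopropylsilyloxy)phenyl]-2-propyl-1,3-dioxolane F4. Heating F4 in xylene at 140 °C should bring about the aromatic propargyl Claisen rearrangement to C4a, a 1,5-hydrogen shift to the same ortho-quinone methide 21 and electrocyclisation to 22.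

Step 14. The methylene trione may be consumed by self-condensation, or the product may exchange its halves by retro-Michael cleavage and recombination, so that symmetrical dimers form beside the mixed one. The fallback sets out from 25 and comes back at 32; it reverses the roles of the two rings. Compound 25 is aminomethylated at C6 with 29 (CH2Cl2, rt, NaHCO3 work-up) to give 1-{6-[(dimethylamino)methyl]-5,7-dihydroxy-2,2-dimethyl-2H-chromen-8-yl}butan-1-one F5. Heating F5 with 28 in 1,4-dioxane at 100 °C should expel dimethylamine to form the ring B ortho-quinone methide 8-butanoyl-5-hydroxy-2,2-dimethyl-6-methylidene-2H-chromen-7(6H)-one F6 (not isolated), which the enolised trione 28 captures at its free ring carbon to give 32.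

**Further compounds**

F1 | step 8 | 1-[2-hydroxy-4,6-bis(methoxymethoxy)phenyl]butan-1-one | CCCC(=O)c1c(O)cc(OCOC)cc1OCOC
F2 | step 8 | 1-{2,4-bis(methoxymethoxy)-6-[(2-methylbut-3-yn-2-yl)oxy]phenyl}butan-1-one | CCCC(=O)c1c(OC(C)(C)C#C)cc(OCOC)cc1OCOC
F3 | step 8 | 1-[5,7-bis(methoxymethoxy)-2,2-dimethyl-2H-chromen-8-yl]butan-1-one | CCCC(=O)c1c(OCOC)cc(OCOC)c2C=CC(C)(C)Oc12
F4 | step 9 | 2-[4-(methoxymethoxy)-2-[(2-methylbut-3-yn-2-yl)oxy]-6-(triisopropylsilyloxy)phenyl]-2-propyl-1,3-dioxolane | CCCC1(c2c(OC(C)(C)C#C)cc(OCOC)cc2O[Si](C(C)C)(C(C)C)C(C)C)OCCO1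
F5 | step 14 | 1-{6-[(dimethylamino)methyl]-5,7-dihydroxy-2,2-dimethyl-2H-chromen-8-yl}butan-1-one | CCCC(=O)c1c(O)c(CN(C)C)c(O)c2C=CC(C)(C)Oc12
F6 | step 14 | 8-butanoyl-5-hydroxy-2,2-dimethyl-6-methylidene-2H-chromen-7(6H)-one | C=C1C(O)=C2C=CC(C)(C)OC2=C(C(=O)CCC)C1=O
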